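Ring A of the chroman-2-one is taken apart at C8–C8a, C6–C7 and C4a–C8a. It carries oxygen on alternate carbons (C5, C7, C8a), with the acyl group on C8 and the stereogenic C4 attached to C4a. A thermal vinylketene–ynol ether benzannulation assembles exactly this pattern in one operation. It leaves only the C8a hydroxyl free for lactonisation and puts a silyl marker on C8 for ipso-acylation. The precursor is a 3-silyloxycyclobut-2-enone whose sp3 ring carbon bears the complete (R)-CH(Ph)CH2CO2Me side chain; its stereocentre comes from catalytic desymmetrisation of 3-phenylglutaric anhydride.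

Key step: step 5

Remark: (triisopropylsilyloxy)acetylene 5 is not a catalogue reagent and is therefore made in step 1; of the two pseudoenantiomeric cinchona thioureas, the one that delivers the (S)-hemiester 7 is used, its sense being confirmed once by the sign of rotation of 7.

Step 1
Reactants: 1 acetylene; 2 triisopropylsilyl trifluoromethanesulfonate
Product: 5 (triisopropylsilyloxy)acetylene, via lithium acetylide 3 (not isolated), via lithium ethynolate 4 (not isolated)
Conditions: n-BuLi, THF, −78 °C; cannulate into t-BuOOLi (t-BuOOH + LiN(SiMe3)2, THF, −78 °C); −78 → −20 °C; then 2, −78 → 0 °C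
Reagents that add atoms: tert-butyl hydroperoxide, CC(C)(C)OO
Why: Electrophilic oxygen transfer from lithium tert-butyl peroxide to an acetylide carbon (the established one-pot conversion of 1-alkynes into silyl ynol ethers) should give ynolate 4, which the bulky silyl triflate captures on oxygen and not on carbon; 3 is kept at or below −20 °C so that it does not disproportionate.

Step 2
Reactants: 6 3-phenylglutaric anhydride
Product: 7 (3S)-5-methoxy-5-oxo-3-phenylpentanoic acid
Conditions: MeOH (10 equiv), 9-amino-9-deoxy-epi-quinine N-[3,5-bis(trifluoromethyl)phenyl]thiourea (5 mol %, or its quinidine-derived pseudoenantiomer), MTBE, 20 °C; acid wash, one recrystallisation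
Reagents that add atoms: methanol, CO
Why: Desymmetrising alcoholysis of a prochiral cyclic anhydride: the quinuclidine nitrogen activates methanol as a general base while the thiourea binds one of the two enantiotopic carbonyl groups, so the C3 stereocentre is set by catalyst control.

Step 3
Reactants: 7 (3S)-5-methoxy-5-oxo-3-phenylpentanoic acid
Product: 8 methyl (3R)-5-chloro-5-oxo-3-phenylpentanoate
Conditions: (COCl)2 (1.2 equiv), DMF (cat.), CH2Cl2, 0 °C → 20 °C; evaporate, use at once
Reagents that add atoms: oxalyl chloride, ClC(=O)C(=O)Cl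
Why: Vilsmeier-type conversion of the acid into its chloride, in which the stereocentre is β to both carbonyl groups and cannot enolise (the descriptor changes only because COCl outranks CO2Me); immediate cold use avoids ester/acyl chloride interchange through a cyclic acyloxonium ion, which would erode the enantiomeric purity.

Step 4
Reactants: 8 methyl (3R)-5-chloro-5-oxo-3-phenylpentanoate; 5 (triisopropylsilyloxy)acetylene
Product: 10 methyl (3R)-3-[2-oxo-4-(triisopropylsilyloxy)cyclobut-3-en-1-yl]-3-phenylpropanoate (both epimers at the ring carbon), via ketene 9 (not isolated)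
Conditions: 5 (2 equiv), Et3N (1.2 equiv), CH2Cl2, 0 → 20 °C, 8 added over 4 h by syringe pump
Reagents that add atoms: none
Why: Dehydrochlorination gives aldoketene 9 at low stationary concentration (dimerisation suppressed) and a ketene–ynol ether [2+2] cycloaddition follows, in which the ketene carbonyl carbon bonds to the unsubstituted, nucleophilic alkyne carbon so that the silyloxy group ends on C3 and the side chain on the sp3 ring carbon; the new ring stereocentre forms unselectively, which is irrelevant because step 5 erases it.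

Step 5
Reactants: 10 methyl (3R)-3-[2-oxo-4-(triisopropylsilyloxy)cyclobut-3-en-1-yl]-3-phenylpropanoate; 11 (ethoxyethynyl)trimethylsilane
Product: 16 methyl (3S)-3-[4-ethoxy-2-hydroxy-6-(triisopropylsilyloxy)-3-(trimethylsilyl)phenyl]-3-phenylpropanoate, via vinylketene 12 (not isolated), via vinylcyclobutenone 13 (not isolated), via dienylketene 14 (not isolated), via cyclohexadienone 15 (not isolated)
Conditions: 11 (2.5 equiv), PhMe (0.3 M), 80 °C, sealed tube, Ar, 24–48 h; strip volatiles below 40 °C; Et3N-deactivated silica
Reagents that add atoms: none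
Why: Danheiser benzannulation: conrotatory four-electron opening of 10 (the alkyl group turning outward, which keeps the stereogenic C–H away from the ketene and closes off a [1,5]-hydrogen shift) gives vinylketene 12, whose carbonyl carbon (future C8a) is attacked by the silicon-bearing, nucleophilic carbon of 11 (future C8) in a [2+2] cycloaddition that also joins C6 to C7, and strain-driven opening of 13 gives dienylketene 14. Ring A is closed by six-electron disrotatory electrocyclisation of 14 (C4a–C8a), and tautomerisation of dienone 15 to the phenol makes the sequence irreversible. The closest known reaction type is the thermal annulation of cyclobutenones with alkoxy- and silyloxyalkynes to resorcinol derivatives. No stereocentre is created: the benzylic centre lies outside the pericyclic array and is untouched, and the epimeric ring carbon of 10 becomes the sp2 carbon C4a. The selectivity needed is the regiochemistry of the ketene–alkyne union, secured by the polarisation of the ynol ether (oxygen lone pair and β-silicon effect both make the silylated carbon the nucleophilic terminus), so that SiMe3 ends on C8 beside the only free hydroxyl. Holding the bath at 80 °C and removing excess 11 before any hotter stage prevents retro-ene loss of ethylene from 11 and acylation of the phenol by the resulting silylketene.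

Step 6
Reactants: 16 methyl (3S)-3-[4-ethoxy-2-hydroxy-6-(triisopropylsilyloxy)-3-(trimethylsilyl)phenyl]-3-phenylpropanoate
Product: 17 (4S)-7-ethoxy-4-phenyl-5-(triisopropylsilyloxy)-8-(trimethylsilyl)chroman-2-one
Conditions: DBU (0.1 equiv), 4 Å MS, PhMe, 80 °C
Reagents that add atoms: none
Why: Intramolecular transesterification of the C8a phenol onto the methyl ester closes the six-membered aryl lactone, pulled forward by uptake of methanol on the sieves and by the compression that the ortho silyloxy group and the benzylic phenyl exert on the side chain; catalytic base is used in place of acid because the electron-rich aryl–silicon bond is acid-labile, and any 17 already formed in step 5 is simply carried along.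

Step 7
Reactants: 17 (4S)-7-ethoxy-4-phenyl-5-(triisopropylsilyloxy)-8-(trimethylsilyl)chroman-2-one; 18 3-(4-methoxyphenyl)propanoic acid
Product: 20 (4S)-7-ethoxy-8-[3-(4-methoxyphenyl)propanoyl]-4-phenyl-5-(triisopropylsilyloxy)chroman-2-one, via acid chloride 19 (not isolated)
Conditions: 18, (COCl)2, DMF (cat.), CH2Cl2, 0 → 20 °C, evaporate; then 17, SnCl4 (1.2 equiv), 2,6-di-tert-butyl-4-methylpyridine (0.3 equiv), CH2Cl2, −78 → −20 °C
Reagents that add atoms: none
Why: Friedel–Crafts ipso-acylation (acyl-desilylation) of an aryltrimethylsilane: attack at C8 gives an arenium ion stabilised by the β-silicon and by the C7 and C5 oxygens and then loses Me3SiCl, whereas C6–H is walled in by OSi(iPr)3 and OEt and has no silicon assistance; no HCl is formed and the hindered pyridine removes adventitious acid, so protodesilylation should not compete.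

Step 8
Reactants: 20 (4S)-7-ethoxy-8-[3-(4-methoxyphenyl)propanoyl]-4-phenyl-5-(triisopropylsilyloxy)chroman-2-one
Product: 22 (4S)-5,7-dihydroxy-8-[3-(4-methoxyphenyl)propanoyl]-4-phenylchroman-2-one, via silyl ether 21 (not isolated)
Conditions: BCl3 (2.5 equiv), CH2Cl2, −78 → 0 °C; MeOH quench, evaporate; then Bu4NF/AcOH (1:1, 1.5 equiv), THF, 0 °C
Reagents that add atoms: none
Why: Chelation-controlled ether cleavage: BCl3 held between the C8 ketone and the C7 oxygen removes only the ortho ethyl group (the remote anisole methyl ether cannot chelate and should survive), after which buffered fluoride cleaves the aryl O–Si bond without opening the aryl lactone; C4 carries no acidic hydrogen and is not at risk.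

Compound list
1 | acetylene | C#C | starting material
2 | triisopropylsilyl trifluoromethanesulfonate | CC(C)[Si](OS(=O)(=O)C(F)(F)F)(C(C)C)C(C)C | starting material
3 | lithium acetylide | [Li+].[C-]#C | intermediate (not isolated)
4 | lithium ethynolate | [Li+].[O-]C#C | intermediate (not isolated)
5 | (triisopropylsilyloxy)acetylene | C#CO[Si](C(C)C)(C(C)C)C(C)C | intermediate
6 | 3-phenylglutaric anhydride | O=C1CC(c2ccccc2)CC(=O)O1 | starting material
7 | (3S)-5-methoxy-5-oxo-3-phenylpentanoic acid | COC(=O)C[C@@H](c1ccccc1)CC(=O)O | intermediate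
8 | methyl (3R)-5-chloro-5-oxo-3-phenylpentanoate | COC(=O)C[C@@H](c1ccccc1)CC(=O)Cl | intermediate
9 | methyl (3R)-5-oxo-3-phenylpent-4-enoate (ketene) | COC(=O)C[C@@H](c1ccccc1)C=C=O | intermediate (not isolated)
10 | methyl (3R)-3-[2-oxo-4-(triisopropylsilyloxy)cyclobut-3-en-1-yl]-3-phenylpropanoate, epimer mixture at the ring carbon | COC(=O)C[C@@H](c1ccccc1)C1C(=O)C=C1O[Si](C(C)C)(C(C)C)C(C)C | intermediate
11 | (ethoxyethynyl)trimethylsilane | CCOC#C[Si](C)(C)C | starting material
12 | methyl (3R,4Z)-7-oxo-3-phenyl-5-(triisopropylsilyloxy)hepta-4,6-dienoate (vinylketene) | COC(=O)C[C@@H](c1ccccc1)/C=C(O[Si](C(C)C)(C(C)C)C(C)C)/C=C=O | intermediate (not isolated)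
13 | methyl (3R,4Z)-5-[2-ethoxy-4-oxo-3-(trimethylsilyl)cyclobut-2-en-1-yl]-3-phenyl-5-(triisopropylsilyloxy)pent-4-enoate (vinylcyclobutenone, both ring epimers) | COC(=O)C[C@@H](c1ccccc1)/C=C(O[Si](C(C)C)(C(C)C)C(C)C)/C1C(OCC)=C([Si](C)(C)C)C1=O | intermediate (not isolated)
14 | methyl (3R,4Z,6E)-7-ethoxy-9-oxo-3-phenyl-5-(triisopropylsilyloxy)-8-(trimethylsilyl)nona-4,6,8-trienoate (dienylketene, cyclisable geometry) | COC(=O)C[C@@H](c1ccccc1)/C=C(O[Si](C(C)C)(C(C)C)C(C)C)/C=C(OCC)\C([Si](C)(C)C)=C=O | intermediate (not isolated)
15 | methyl (3R)-3-[4-ethoxy-2-oxo-6-(triisopropylsilyloxy)-3-(trimethylsilyl)cyclohexa-3,5-dien-1-yl]-3-phenylpropanoate (both ring epimers) | COC(=O)C[C@@H](c1ccccc1)C1C(=O)C([Si](C)(C)C)=C(OCC)C=C1O[Si](C(C)C)(C(C)C)C(C)C | intermediate (not isolated)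
16 | methyl (3S)-3-[4-ethoxy-2-hydroxy-6-(triisopropylsilyloxy)-3-(trimethylsilyl)phenyl]-3-phenylpropanoate | COC(=O)C[C@@H](c1ccccc1)c1c(O[Si](C(C)C)(C(C)C)C(C)C)cc(OCC)c([Si](C)(C)C)c1O | intermediate
17 | (4S)-7-ethoxy-4-phenyl-5-(triisopropylsilyloxy)-8-(trimethylsilyl)chroman-2-one | O=C1C[C@@H](c2ccccc2)c2c(O[Si](C(C)C)(C(C)C)C(C)C)cc(OCC)c([Si](C)(C)C)c2O1 | intermediate
18 | 3-(4-methoxyphenyl)propanoic acid | COc1ccc(CCC(=O)O)cc1 | starting material
19 | 3-(4-methoxyphenyl)propanoyl chloride | COc1ccc(CCC(=O)Cl)cc1 | intermediate (not isolated)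
20 | (4S)-7-ethoxy-8-[3-(4-methoxyphenyl)propanoyl]-4-phenyl-5-(triisopropylsilyloxy)chroman-2-one | O=C1C[C@@H](c2ccccc2)c2c(O[Si](C(C)C)(C(C)C)C(C)C)cc(OCC)c(C(=O)CCc3ccc(OC)cc3)c2O1 | intermediate
21 | (4S)-7-hydroxy-8-[3-(4-methoxyphenyl)propanoyl]-4-phenyl-5-(triisopropylsilyloxy)chroman-2-one | O=C1C[C@@H](c2ccccc2)c2c(O[Si](C(C)C)(C(C)C)C(C)C)cc(O)c(C(=O)CCc3ccc(OC)cc3)c2O1 | intermediate (not isolated)
22 | (4S)-5,7-dihydroxy-8-[3-(4-methoxyphenyl)propanoyl]-4-phenylchroman-2-one (CNP0240692.1) | COc1ccc(CCC(=O)c2c(O)cc(O)c3c2OC(=O)C[C@H]3c2ccccc2)cc1 | target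

Total step count: 8. Longest linear sequence: 7 steps (6 → 7 → 8 → 10 → 16 → 17 → 20 → 22, steps 2 to 8).

Steps most likely to fail

Step 5. The hindered, silicon-bearing alkyne may capture the vinylketene too slowly, so that ketene dimerisation, the [1,5]-hydrogen shift of the minor inward rotamer, or retro-ene fragmentation of 11 take over. The fallback sets out from 10 and comes back at 20; it moves regiocontrol from silicon to the phenol. The annulation would be run with unhindered ethoxyacetylene (PhMe, 80 °C) to give methyl (3S)-3-[4-ethoxy-2-hydroxy-6-(triisopropylsilyloxy)phenyl]-3-phenylpropanoate F1. Its single free hydroxyl would be esterified with 19 (Et3N, DMAP cat., CH2Cl2, 0 °C) to methyl (3S)-3-[4-ethoxy-2-[3-(4-methoxyphenyl)propanoyloxy]-6-(triisopropylsilyloxy)phenyl]-3-phenylpropanoate F2. A TiCl4-promoted Fries rearrangement should then deliver the acyl group to the only open ortho carbon (C8), giving methyl (3S)-3-[4-ethoxy-2-hydroxy-3-[3-(4-methoxyphenyl)propanoyl]-6-(triisopropylsilyloxy)phenyl]-3-phenylpropanoate F3. Acid-catalysed lactonisation (p-TsOH cat., PhMe, 80 °C; no aryl–silicon bond is left to lose) returns to 20.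

Step 7. Protodesilylation by adventitious acid may precede acylation, after which C6 and C8 would compete, or the Lewis acid may strip the silyl ether. The fallback sets out from 17 and comes back at 20. Ipso-iododesilylation with ICl (CH2Cl2, −78 °C) should give (4S)-7-ethoxy-8-iodo-4-phenyl-5-(triisopropylsilyloxy)chroman-2-one F4. F4 would then be joined, in a carbonylative Suzuki–Miyaura coupling (CO 1 atm, Pd(PPh3)4, K3PO4, THF, 50 °C), with B-[2-(4-methoxyphenyl)ethyl]-9-borabicyclo[3.3.1]nonane F5, made beforehand from 4-methoxystyrene and 9-borabicyclo[3.3.1]nonane.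

Step 1. Monolithium acetylide may disproportionate to Li2C2, or oxygen transfer may stay incomplete. The fallback sets out from 2 and comes back at 5. Commercial 3-phenylisoxazole would be lithiated at C5 (n-BuLi, THF, −78 °C) to 5-lithio-3-phenylisoxazole F6, which should fragment on warming to −40 °C into benzonitrile and lithium ethynolate 4; 2 then silylates 4 on oxygen as in step 1.

Further compounds
F1 | step 5 | methyl (3S)-3-[4-ethoxy-2-hydroxy-6-(triisopropylsilyloxy)phenyl]-3-phenylpropanoate | COC(=O)C[C@@H](c1ccccc1)c1c(O[Si](C(C)C)(C(C)C)C(C)C)cc(OCC)cc1O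
F2 | step 5 | methyl (3S)-3-[4-ethoxy-2-[3-(4-methoxyphenyl)propanoyloxy]-6-(triisopropylsilyloxy)phenyl]-3-phenylpropanoate | COC(=O)C[C@@H](c1ccccc1)c1c(O[Si](C(C)C)(C(C)C)C(C)C)cc(OCC)cc1OC(=O)CCc1ccc(OC)cc1
F3 | step 5 | methyl (3S)-3-[4-ethoxy-2-hydroxy-3-[3-(4-methoxyphenyl)propanoyl]-6-(triisopropylsilyloxy)phenyl]-3-phenylpropanoate | COC(=O)C[C@@H](c1ccccc1)c1c(O[Si](C(C)C)(C(C)C)C(C)C)cc(OCC)c(C(=O)CCc2ccc(OC)cc2)c1O
F4 | step 7 | (4S)-7-ethoxy-8-iodo-4-phenyl-5-(triisopropylsilyloxy)chroman-2-one | O=C1C[C@@H](c2ccccc2)c2c(O[Si](C(C)C)(C(C)C)C(C)C)cc(OCC)c(I)c2O1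
F5 | step 7 | B-[2-(4-methoxyphenyl)ethyl]-9-borabicyclo[3.3.1]nonane | COc1ccc(CCB2C3CCCC2CCC3)cc1
F6 | step 1 | 5-lithio-3-phenylisoxazole | [Li]c1cc(-c2ccccc2)no1
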